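**Retrosynthetic overview**
- Numbering (drimane): ring A = C1–C5 and C10, ring B = C5–C10, C11 = exocyclic benzylic carbon; arene C1′ (on C11), C2′ (sulfate), C3′ (CHO), C4′ and C5′ (OH), C6′ (H).
- Feature: C9 of ring B lies between quaternary C10 and the C8 methine and carries the exocyclic C9=C11 bond. It is therefore made the silicon-bearing carbon of an aryl vinylsilane, and the aryl group cis to C8 is what holds the C8 methyl axial.
- Key disconnection: C4–C5 and C9–C10 are cut together. An acid-initiated cascade closes ring A first and ring B second and ends by ipso-desilylation, with the sulfate diester, pivalates and formyl group already on the arene.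
- Precursor: syn silyl-copper addition (silicon to C9) to an aryl alkyne, itself made by Sonogashira coupling of a C15 dienyne (chiral bromo alcohol plus geranyl sulfone) with an aryl iodide built from sesamol.
- Endgame: reductive removal of the trichloroethyl group, then methanolysis of the pivalates and acidification.

Key step: step 16

Assumption: the (R)-enantiomer of 2-hydroxy-2′-methoxy-1,1′-binaphthyl is taken as the one whose SnCl4 complex leads to the 5S,10S fold (matched with (S)-C8); if the sense proves opposite, the (S)-ligand is used with no other change. The silyl group is PhMe2Si, the group delivered by the commercial silylboronate.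

**Route**

Step 1
Reactants: 1 (R)-3-bromo-2-methylpropan-1-ol
Product: 2 (R)-(3-bromo-2-methylpropoxy)(tert-butyl)dimethylsilane
Conditions: TBSCl, imidazole, CH2Cl2, 0 °C → rt
Reagents that add atoms: tert-butyldimethylsilyl chloride, CC(C)(C)[Si](C)(C)Cl
Why: Imidazole-promoted O-silylation of the primary alcohol is routine and protects the hydroxyl against the carbanion and hydride steps that follow, the stereocentre (future C8) being untouched.

Step 2
Reactants: 3 geranyl bromide, (2E)-1-bromo-3,7-dimethylocta-2,6-diene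
Product: 4 geranyl phenyl sulfone, {[(2E)-3,7-dimethylocta-2,6-dien-1-yl]sulfonyl}benzene
Conditions: PhSO2Na, DMF, 0 °C → rt
Reagents that add atoms: sodium benzenesulfinate, [Na+].[O-]S(=O)c1ccccc1
Why: Sulfinate S-alkylation (SN2 at the primary allylic carbon) gives the allylic sulfone with the E-alkene intact and provides the carbanion-stabilising group for the chain coupling.

Step 3
Reactants: 4 geranyl phenyl sulfone; 2 (R)-(3-bromo-2-methylpropoxy)(tert-butyl)dimethylsilane
Product: 6 tert-butyldimethyl{[(2S,5E)-2,6,10-trimethyl-4-(phenylsulfonyl)undeca-5,9-dien-1-yl]oxy}silane (both C4 epimers), via lithiated sulfone 5 (not isolated)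
Conditions: n-BuLi, THF–DMPU, −78 °C; then 2, −78 °C → rt
Reagents that add atoms: none
Why: The lithiated allylic sulfone is a soft, weakly basic carbanion that is alkylated at its α-carbon by primary halides (allylic sulfone alkylation), here joining C6 to C7, and the new sulfonyl-bearing centre is immaterial because the sulfone is removed in step 4.

Step 4
Reactants: 6 tert-butyldimethyl{[(2S,5E)-2,6,10-trimethyl-4-(phenylsulfonyl)undeca-5,9-dien-1-yl]oxy}silane
Product: 7 tert-butyldimethyl{[(2S,5E)-2,6,10-trimethylundeca-5,9-dien-1-yl]oxy}silane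
Conditions: PdCl2(Ph2PCH2CH2CH2PPh2) (5 mol %), LiBHEt3, THF, 0 °C
Reagents that add atoms: none
Why: Palladium-catalysed reductive desulfonylation should proceed by ionisation of the allylic sulfone to a π-allyl complex of divalent palladium and hydride delivery from LiBHEt3 to the less substituted terminus (C6), which keeps the trisubstituted E-C5=C10 alkene in place.

Step 5
Reactants: 7 tert-butyldimethyl{[(2S,5E)-2,6,10-trimethylundeca-5,9-dien-1-yl]oxy}silane
Product: 8 (2S,5E)-2,6,10-trimethylundeca-5,9-dien-1-ol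
Conditions: camphorsulfonic acid (10 mol %), MeOH–CH2Cl2, 0 °C
Reagents that add atoms: none
Why: Acid-catalysed methanolysis cleaves the primary silyl ether under conditions too mild to protonate the trisubstituted alkenes.

Step 6
Reactants: 8 (2S,5E)-2,6,10-trimethylundeca-5,9-dien-1-ol
Product: 10 (3S,6E)-3,7,11-trimethyldodeca-6,10-dien-1-yne, via aldehyde 9 (not isolated)
Conditions: Dess–Martin periodinane, CH2Cl2, 0 °C → rt; filtration through silica; then dimethyl (1-diazo-2-oxopropyl)phosphonate, K2CO3, MeOH, 0 °C → rt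
Reagents that add atoms: dimethyl (1-diazo-2-oxopropyl)phosphonate, CC(=O)C(=[N+]=[N-])P(=O)(OC)OC
Why: Dess–Martin oxidation followed at once by Ohira–Bestmann homologation (a Seyferth–Gilbert-type alkynylation through a diazoalkene and 1,2-hydride shift) turns CH2OH into the C9≡C11 alkyne, and using the crude aldehyde cold with a weak base should keep the adjacent C8 stereocentre from epimerising.

Step 7
Reactants: 11 sesamol (1,3-benzodioxol-5-ol)
Product: 12 5-(methoxymethoxy)-1,3-benzodioxole
Conditions: MOMCl, i-Pr2NEt, CH2Cl2, 0 °C → rt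
Reagents that add atoms: chloromethyl methyl ether, COCCl
Why: Williamson-type O-alkylation installs the methoxymethyl ether, which is both a protecting group and a directing group for the metalation in step 8.

Step 8
Reactants: 12 5-(methoxymethoxy)-1,3-benzodioxole
Product: 15 5-hydroxy-1,3-benzodioxole-4-carbaldehyde, via aryllithium 13 (not isolated), via MOM-protected aldehyde 14 (not isolated)
Conditions: n-BuLi, TMEDA, THF, −78 → 0 °C; DMF, −78 °C → rt; then 3 M HCl, MeOH, rt
Reagents that add atoms: N,N-dimethylformamide, CN(C)C=O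
Why: Directed ortho-metalation should occur at C4, the only position flanked by two coordinating oxygens (the MOM ether and a dioxole oxygen), DMF formylates the aryllithium, and the acidic methanolic work-up removes the MOM group, which is especially labile next to the chelating formyl group.

Step 9
Reactants: 15 5-hydroxy-1,3-benzodioxole-4-carbaldehyde
Product: 16 5-hydroxy-6-iodo-1,3-benzodioxole-4-carbaldehyde
Conditions: NIS, CF3CO2H (10 mol %), MeCN, 0 °C → rt
Reagents that add atoms: N-iodosuccinimide, O=C1CCC(=O)N1I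
Why: Electrophilic aromatic iodination goes to C6, the only free position ortho to the phenol and also para to a dioxole oxygen, whereas C7 is para to the formyl-bearing carbon and is not activated by the hydroxyl.

Step 10
Reactants: 16 5-hydroxy-6-iodo-1,3-benzodioxole-4-carbaldehyde
Product: 17 4-formyl-6-iodo-1,3-benzodioxol-5-yl 2,2,2-trichloroethyl sulfate
Conditions: Cl3CCH2OSO2Cl, Et3N, DMAP (20 mol %), THF, 0 °C → rt
Reagents that add atoms: 2,2,2-trichloroethyl chlorosulfate, ClS(=O)(=O)OCC(Cl)(Cl)Cl
Why: DMAP-catalysed O-sulfonylation of the phenol by the chlorosulfate gives the aryl trichloroethyl sulfate, so the sulfate is fixed on the one free hydroxyl (future C2′) before the catechol is unmasked.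

Step 11
Reactants: 17 4-formyl-6-iodo-1,3-benzodioxol-5-yl 2,2,2-trichloroethyl sulfate
Product: 18 2-formyl-3,4-dihydroxy-6-iodophenyl 2,2,2-trichloroethyl sulfate
Conditions: BCl3, CH2Cl2, −78 → 0 °C; then H2O
Reagents that add atoms: none
Why: Lewis-acid cleavage of the methylenedioxy acetal by BCl3, helped by chelation to the neighbouring formyl group, should free the catechol while the sulfate diester, which behaves like an aryl sulfonate, and the aryl iodide stay intact.

Step 12
Reactants: 18 2-formyl-3,4-dihydroxy-6-iodophenyl 2,2,2-trichloroethyl sulfate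
Product: 19 2-formyl-6-iodo-3,4-bis(pivaloyloxy)phenyl 2,2,2-trichloroethyl sulfate
Conditions: PivCl, Et3N, DMAP (10 mol %), CH2Cl2, 0 °C → rt
Reagents that add atoms: pivaloyl chloride, CC(C)(C)C(Cl)=O
Why: DMAP-catalysed acylation converts both phenols into pivalates, base-labile groups that are bulky enough to survive the coupling steps and that keep the arene electron-poor.

Step 13
Reactants: 19 2-formyl-6-iodo-3,4-bis(pivaloyloxy)phenyl 2,2,2-trichloroethyl sulfate
Product: 20 2-(dimethoxymethyl)-6-iodo-3,4-bis(pivaloyloxy)phenyl 2,2,2-trichloroethyl sulfate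
Conditions: HC(OMe)3, p-TsOH (5 mol %), MeOH, rt; Et3N quench
Reagents that add atoms: trimethyl orthoformate, COC(OC)OC; methanol, CO
Why: Acid-catalysed acetalisation with the orthoformate as water scavenger masks the aldehyde, which would otherwise add the silyl-copper reagent of step 15, and the hindered pivalates are not transesterified at room temperature.

Step 14
Reactants: 20 2-(dimethoxymethyl)-6-iodo-3,4-bis(pivaloyloxy)phenyl 2,2,2-trichloroethyl sulfate; 10 (3S,6E)-3,7,11-trimethyldodeca-6,10-dien-1-yne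
Product: 21 2-(dimethoxymethyl)-3,4-bis(pivaloyloxy)-6-[(3S,6E)-3,7,11-trimethyldodeca-6,10-dien-1-yn-1-yl]phenyl 2,2,2-trichloroethyl sulfate
Conditions: PdCl2(PPh3)2 (3 mol %), CuI (5 mol %), Et3N, THF, rt, degassed
Reagents that add atoms: none
Why: Sonogashira coupling of the electron-poor aryl iodide with the terminal alkyne forms the C11–C1′ bond under mild amine conditions that leave the sulfate diester, pivalates and acetal untouched.

Step 15
Reactants: 21 2-(dimethoxymethyl)-3,4-bis(pivaloyloxy)-6-[(3S,6E)-3,7,11-trimethyldodeca-6,10-dien-1-yn-1-yl]phenyl 2,2,2-trichloroethyl sulfate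
Product: 23 2-formyl-6-{(1E,3S,6E)-2-[dimethyl(phenyl)silyl]-3,7,11-trimethyldodeca-1,6,10-trien-1-yl}-3,4-bis(pivaloyloxy)phenyl 2,2,2-trichloroethyl sulfate (silicon on C9 and trans to the arene; arene cis to C8), via vinylsilane acetal 22 (not isolated)
Conditions: PhMe2Si–Bpin, CuCl (5 mol %), Xantphos (5 mol %), NaOt-Bu (5 mol %), MeOH (2 equiv), THF, 0 °C → rt; then 1 M HCl, THF, rt
Reagents that add atoms: (dimethylphenylsilyl)boronic acid pinacol ester, C[Si](C)(c1ccccc1)B1OC(C)(C)C(C)(C)O1; water, O
Why: Copper-catalysed silyl-metalation (silylcupration then protonation) adds Cu–Si syn across the alkyne with copper at the aryl-stabilised C11 and silicon at C9, methanol replaces copper by hydrogen with retention so that silicon is trans and C8 cis to the arene, and the aqueous acid then hydrolyses the acetal; this electronically controlled addition is used because platinum-catalysed hydrosilylation of an ortho-substituted aryl alkyne would put silicon on C11.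

Step 16
Reactants: 23 2-formyl-6-{(1E,3S,6E)-2-[dimethyl(phenyl)silyl]-3,7,11-trimethyldodeca-1,6,10-trien-1-yl}-3,4-bis(pivaloyloxy)phenyl 2,2,2-trichloroethyl sulfate
Product: 24 2-formyl-3,4-bis(pivaloyloxy)-6-{(E)-[(2S,4aS,8aS)-2,5,5,8a-tetramethyloctahydronaphthalen-1(2H)-ylidene]methyl}phenyl 2,2,2-trichloroethyl sulfate
Conditions: SnCl4 (2.5 equiv)·(R)-2-hydroxy-2′-methoxy-1,1′-binaphthyl (2.75 equiv), premixed, CH2Cl2, −78 °C, slow addition of 23, 1–3 d; sat. NaHCO3
Reagents that add atoms: none
Why: Proposed new method: the tin-bound chiral phenol is a strong, bulky Brønsted acid that should protonate the most accessible alkene at C3, after which the C4 cation is attacked by the E-C5=C10 alkene and the C10 cation by the silicon-bearing C9, placing charge on C11 (β to silicon and benzylic) and ending with loss of the silyl group with retention, so that the arene stays trans to C10; the closest known reaction types are the enantioselective proton-initiated polyene bicyclisation with SnCl4–binaphthol acids and the vinylsilane-terminated cation–olefin cyclisation in the exocyclic mode, but a vinylsilane carrying an aryl group on its far carbon has not been used to end such a cascade. Ring A closes 6-endo (C4–C5) and ring B closes 6-exo (C9–C10) through a chair–chair array. C5 and C10 come from anti addition across the E-alkene (trans fusion) and their absolute sense from the chiral acid, reinforced by (S)-C8: the arene cis to C8 keeps the C8 hydrogen in the plane of C9=C11 (allylic 1,3-strain), so the methyl group is axial and the fold leading to 5S,10S is the matched one. The step needs protonation at the terminal alkene rather than at the vinylsilane, and capture of the C10 cation by C9 rather than proton loss; the electron-poor arene (sulfate diester, pivalates, formyl) and the hindered vinylsilane should suppress protodesilylation and arene capture, while silicon makes C9 the only terminating carbon and fixes the alkene geometry.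

Step 17
Reactants: 24 2-formyl-3,4-bis(pivaloyloxy)-6-{(E)-[(2S,4aS,8aS)-2,5,5,8a-tetramethyloctahydronaphthalen-1(2H)-ylidene]methyl}phenyl 2,2,2-trichloroethyl sulfate
Product: 25 ammonium 2-formyl-3,4-bis(pivaloyloxy)-6-{(E)-[(2S,4aS,8aS)-2,5,5,8a-tetramethyloctahydronaphthalen-1(2H)-ylidene]methyl}phenyl sulfate
Conditions: Zn dust, HCO2NH4, MeOH, rt
Reagents that add atoms: ammonium formate, [NH4+].[O-]C=O
Why: Zinc reduces a C–Cl bond of the trichloroethyl group and β-elimination (reductive fragmentation) expels 1,1-dichloroethene and the sulfate monoester anion, which unlike the diester is not electrophilic at sulfur and so survives the methanolysis of step 18, while pivalates, the hindered aldehyde and the alkene should not be reduced.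

Step 18
Reactants: 25 ammonium 2-formyl-3,4-bis(pivaloyloxy)-6-{(E)-[(2S,4aS,8aS)-2,5,5,8a-tetramethyloctahydronaphthalen-1(2H)-ylidene]methyl}phenyl sulfate
Product: 27 2-formyl-3,4-dihydroxy-6-{(E)-[(2S,4aS,8aS)-2,5,5,8a-tetramethyloctahydronaphthalen-1(2H)-ylidene]methyl}phenyl hydrogen sulfate (CNP0149861.1), via potassium sulfate salt 26 (not isolated)
Conditions: K2CO3, degassed MeOH, 0 °C → rt, Ar; then 1 M HCl to pH 2, 0 °C
Reagents that add atoms: none
Why: Base-mediated transesterification removes both aryl pivalates as methyl pivalate without touching the anionic sulfate, and acidification in the cold protonates the sulfate and the catechol to give the target.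

**Compound list**

1 | (R)-3-bromo-2-methylpropan-1-ol | OC[C@@H](C)CBr | starting material
2 | (R)-(3-bromo-2-methylpropoxy)(tert-butyl)dimethylsilane | CC(C)(C)[Si](C)(C)OC[C@@H](C)CBr | intermediate
3 | geranyl bromide | CC(C)=CCC/C(C)=C/CBr | starting material
4 | geranyl phenyl sulfone | CC(C)=CCC/C(C)=C/CS(=O)(=O)c1ccccc1 | intermediate
5 | lithiated geranyl phenyl sulfone | CC(C)=CCC/C(C)=C/C([Li])S(=O)(=O)c1ccccc1 | intermediate
6 | tert-butyldimethyl{[(2S,5E)-2,6,10-trimethyl-4-(phenylsulfonyl)undeca-5,9-dien-1-yl]oxy}silane (C4 epimers) | CC(C)=CCC/C(C)=C/C(C[C@H](C)CO[Si](C)(C)C(C)(C)C)S(=O)(=O)c1ccccc1 | intermediate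
7 | tert-butyldimethyl{[(2S,5E)-2,6,10-trimethylundeca-5,9-dien-1-yl]oxy}silane | CC(C)=CCC/C(C)=C/CC[C@H](C)CO[Si](C)(C)C(C)(C)C | intermediate
8 | (2S,5E)-2,6,10-trimethylundeca-5,9-dien-1-ol | CC(C)=CCC/C(C)=C/CC[C@H](C)CO | intermediate
9 | (2S,5E)-2,6,10-trimethylundeca-5,9-dienal | CC(C)=CCC/C(C)=C/CC[C@H](C)C=O | intermediate
10 | (3S,6E)-3,7,11-trimethyldodeca-6,10-dien-1-yne | C#C[C@@H](C)CC/C=C(\C)CCC=C(C)C | intermediate
11 | sesamol (1,3-benzodioxol-5-ol) | Oc1ccc2OCOc2c1 | starting material
12 | 5-(methoxymethoxy)-1,3-benzodioxole | COCOc1ccc2OCOc2c1 | intermediate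
13 | [5-(methoxymethoxy)-1,3-benzodioxol-4-yl]lithium | COCOc1ccc2OCOc2c1[Li] | intermediate
14 | 5-(methoxymethoxy)-1,3-benzodioxole-4-carbaldehyde | COCOc1ccc2OCOc2c1C=O | intermediate
15 | 5-hydroxy-1,3-benzodioxole-4-carbaldehyde | O=Cc1c(O)ccc2OCOc12 | intermediate
16 | 5-hydroxy-6-iodo-1,3-benzodioxole-4-carbaldehyde | O=Cc1c(O)c(I)cc2OCOc12 | intermediate
17 | 4-formyl-6-iodo-1,3-benzodioxol-5-yl 2,2,2-trichloroethyl sulfate | O=Cc1c(OS(=O)(=O)OCC(Cl)(Cl)Cl)c(I)cc2OCOc12 | intermediate
18 | 2-formyl-3,4-dihydroxy-6-iodophenyl 2,2,2-trichloroethyl sulfate | O=Cc1c(OS(=O)(=O)OCC(Cl)(Cl)Cl)c(I)cc(O)c1O | intermediate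
19 | 2-formyl-6-iodo-3,4-bis(pivaloyloxy)phenyl 2,2,2-trichloroethyl sulfate | O=Cc1c(OS(=O)(=O)OCC(Cl)(Cl)Cl)c(I)cc(OC(=O)C(C)(C)C)c1OC(=O)C(C)(C)C | intermediate
20 | 2-(dimethoxymethyl)-6-iodo-3,4-bis(pivaloyloxy)phenyl 2,2,2-trichloroethyl sulfate | COC(OC)c1c(OS(=O)(=O)OCC(Cl)(Cl)Cl)c(I)cc(OC(=O)C(C)(C)C)c1OC(=O)C(C)(C)C | intermediate
21 | 2-(dimethoxymethyl)-3,4-bis(pivaloyloxy)-6-[(3S,6E)-3,7,11-trimethyldodeca-6,10-dien-1-yn-1-yl]phenyl 2,2,2-trichloroethyl sulfate | C[C@@H](CC/C=C(\C)CCC=C(C)C)C#Cc1cc(OC(=O)C(C)(C)C)c(OC(=O)C(C)(C)C)c(C(OC)OC)c1OS(=O)(=O)OCC(Cl)(Cl)Cl | intermediate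
22 | 2-(dimethoxymethyl)-6-{(1E,3S,6E)-2-[dimethyl(phenyl)silyl]-3,7,11-trimethyldodeca-1,6,10-trien-1-yl}-3,4-bis(pivaloyloxy)phenyl 2,2,2-trichloroethyl sulfate | C[C@@H](CC/C=C(\C)CCC=C(C)C)/C([Si](C)(C)c1ccccc1)=C\c1cc(OC(=O)C(C)(C)C)c(OC(=O)C(C)(C)C)c(C(OC)OC)c1OS(=O)(=O)OCC(Cl)(Cl)Cl | intermediate
23 | 2-formyl-6-{(1E,3S,6E)-2-[dimethyl(phenyl)silyl]-3,7,11-trimethyldodeca-1,6,10-trien-1-yl}-3,4-bis(pivaloyloxy)phenyl 2,2,2-trichloroethyl sulfate | C[C@@H](CC/C=C(\C)CCC=C(C)C)/C([Si](C)(C)c1ccccc1)=C\c1cc(OC(=O)C(C)(C)C)c(OC(=O)C(C)(C)C)c(C=O)c1OS(=O)(=O)OCC(Cl)(Cl)Cl | intermediate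
24 | 2-formyl-3,4-bis(pivaloyloxy)-6-{(E)-[(2S,4aS,8aS)-2,5,5,8a-tetramethyloctahydronaphthalen-1(2H)-ylidene]methyl}phenyl 2,2,2-trichloroethyl sulfate | C[C@H]1CC[C@H]2C(C)(C)CCC[C@]2(C)/C1=C/c1cc(OC(=O)C(C)(C)C)c(OC(=O)C(C)(C)C)c(C=O)c1OS(=O)(=O)OCC(Cl)(Cl)Cl | intermediate
25 | ammonium 2-formyl-3,4-bis(pivaloyloxy)-6-{(E)-[(2S,4aS,8aS)-2,5,5,8a-tetramethyloctahydronaphthalen-1(2H)-ylidene]methyl}phenyl sulfate | C[C@H]1CC[C@H]2C(C)(C)CCC[C@]2(C)/C1=C/c1cc(OC(=O)C(C)(C)C)c(OC(=O)C(C)(C)C)c(C=O)c1OS(=O)(=O)[O-].[NH4+] | intermediate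
26 | potassium 2-formyl-3,4-dihydroxy-6-{(E)-[(2S,4aS,8aS)-2,5,5,8a-tetramethyloctahydronaphthalen-1(2H)-ylidene]methyl}phenyl sulfate | C[C@H]1CC[C@H]2C(C)(C)CCC[C@]2(C)/C1=C/c1cc(O)c(O)c(C=O)c1OS(=O)(=O)[O-].[K+] | intermediate
27 | 2-formyl-3,4-dihydroxy-6-{(E)-[(2S,4aS,8aS)-2,5,5,8a-tetramethyloctahydronaphthalen-1(2H)-ylidene]methyl}phenyl hydrogen sulfate (CNP0149861.1) | C[C@H]1CC[C@H]2C(C)(C)CCC[C@]2(C)/C1=C/c1cc(O)c(O)c(C=O)c1OS(=O)(=O)O | target

**Step count**

Total steps: 18. Longest linear sequence: 12 steps (11 → 27, steps 7–18); the side-chain branch (steps 1–6) joins at step 14.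

**Steps most likely to fail**

1. Step 16 (Proposed new method). After ring A has closed, the C10 cation may lose a proton faster than it is captured by the crowded, electronically deactivated silyl-bearing C9, or the vinylsilane may be protodesilylated before the cascade starts; binding of SnCl4 to the formyl group may also erode facial selectivity. The fallback uses known chemistry, sets out from 21 and comes back at 24. The alkyne 21 is semi-hydrogenated (H2, Pd on CaCO3 poisoned with Pb(OAc)2, quinoline, EtOAc) to 2-(dimethoxymethyl)-3,4-bis(pivaloyloxy)-6-[(1Z,3S,6E)-3,7,11-trimethyldodeca-1,6,10-trien-1-yl]phenyl 2,2,2-trichloroethyl sulfate F1. The acetal is hydrolysed (1 M HCl, THF) to 2-formyl-3,4-bis(pivaloyloxy)-6-[(1Z,3S,6E)-3,7,11-trimethyldodeca-1,6,10-trien-1-yl]phenyl 2,2,2-trichloroethyl sulfate F2. F2 is cyclised with the same SnCl4–binaphthol acid. An aryl-substituted alkene is a known terminator of cation–olefin polycyclisation, the arene cis to C8 still holds the methyl axial, C9 now bears hydrogen and not silicon, and proton loss from the benzylic C11 cation should give 24.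

2. Step 15. The silyl-copper species may attack the C–Cl bonds of the trichloroethyl group or the aryl esters, or silicon may be delivered to C11.

3. Step 11. The strong Lewis acid may cleave the sulfate diester or stop at partial opening of the acetal. The fallback unmasks the catechol before any sulfate is present; it sets out from 16 and comes back at 18.
   - BBr3 (CH2Cl2, −78 → 0 °C) converts 16 into 2,3,6-trihydroxy-5-iodobenzaldehyde F3.
   - Phenylboronic acid (toluene, azeotropic removal of water) bridges only the vicinal C4′/C5′ hydroxyls, giving 5-hydroxy-6-iodo-2-phenyl-1,3,2-benzodioxaborole-4-carbaldehyde F4.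
   - The remaining C2′ hydroxyl is sulfated as in step 10 to 4-formyl-6-iodo-2-phenyl-1,3,2-benzodioxaborol-5-yl 2,2,2-trichloroethyl sulfate F5.
   - Mild aqueous hydrolysis (THF–H2O) releases the catechol 18.

**Further compounds**

F1 | step 16 | 2-(dimethoxymethyl)-3,4-bis(pivaloyloxy)-6-[(1Z,3S,6E)-3,7,11-trimethyldodeca-1,6,10-trien-1-yl]phenyl 2,2,2-trichloroethyl sulfate | C[C@@H](CC/C=C(\C)CCC=C(C)C)/C=C\c1cc(OC(=O)C(C)(C)C)c(OC(=O)C(C)(C)C)c(C(OC)OC)c1OS(=O)(=O)OCC(Cl)(Cl)Cl
F2 | step 16 | 2-formyl-3,4-bis(pivaloyloxy)-6-[(1Z,3S,6E)-3,7,11-trimethyldodeca-1,6,10-trien-1-yl]phenyl 2,2,2-trichloroethyl sulfate | C[C@@H](CC/C=C(\C)CCC=C(C)C)/C=C\c1cc(OC(=O)C(C)(C)C)c(OC(=O)C(C)(C)C)c(C=O)c1OS(=O)(=O)OCC(Cl)(Cl)Cl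
F3 | step 11 | 2,3,6-trihydroxy-5-iodobenzaldehyde | O=Cc1c(O)c(I)cc(O)c1O
F4 | step 11 | 5-hydroxy-6-iodo-2-phenyl-1,3,2-benzodioxaborole-4-carbaldehyde | O=Cc1c(O)c(I)cc2OB(c3ccccc3)Oc12
F5 | step 11 | 4-formyl-6-iodo-2-phenyl-1,3,2-benzodioxaborol-5-yl 2,2,2-trichloroethyl sulfate | O=Cc1c(OS(=O)(=O)OCC(Cl)(Cl)Cl)c(I)cc2OB(c3ccccc3)Oc12
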